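## Retrosynthetic overview

1. The target comes from its 2-(trimethylsilyl)ethyl ester 33; the C6 chloride is installed late by SN2 inversion of a 6-alcohol, and the four acetates and the acid are unmasked at the end.
2. Key disconnection C8–C9: the ten-membered carbocycle is closed last by SmI2 ketyl addition of the C9 aldehyde (carbonyl carbon with reversed polarity) to the β-carbon C8 of a 4-alkoxy-3-methylbutenolide, which creates C8, C9 and C17.
3. Seco-aldehyde 29 comes from a chelation-controlled Mukaiyama aldol (C1–C2, quaternary C1) between west enol silane 9 and east aldehyde 24, followed by C14 reduction.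
4. West fragment 9 (cyclohexane, formed first) comes from a catalytic asymmetric Diels–Alder reaction of a 2-silyloxydiene with an acrylate, then ester-enolate hydroxylation at C11.
5. East fragment 24 comes from Brown alkoxyallylboration (C3, C4), Mitsunobu etherification with purchased 3-methyltetronic acid, and an intramolecular vinylogous aldol that closes the pyran (C6, C7). Ring order: cyclohexane, then pyran on the butenolide, then the ten-membered ring.

Assumption: locants follow briarane numbering (C1 quaternary with Me C15; C2, C3, C9, C14 acetoxy carbons; C4 ether CH; C5=C16H2; C6 Cl; C7 lactone O–CH; C8 ether carbon; C10 ring-fusion CH; C11 with OH and C20 acid; C17 with Me C19; C18 lactone C=O), and the (R)-oxazaborolidinium catalyst of step 3 is taken to give adduct 6 as drawn (otherwise its enantiomer is used).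

## Route

Step 1
Reactants: 1 (tert-butyldimethylsilyloxy)acetaldehyde; 2 3-(triphenylphosphoranylidene)butan-2-one
Product: 3 (E)-5-[(tert-butyldimethylsilyl)oxy]-3-methylpent-3-en-2-one
Conditions: toluene, 90 °C
Reagents that add atoms: none
Why: Wittig olefination with a stabilised α-branched ylide gives the trisubstituted (E)-enone selectively.

Step 2
Reactants: 3 (E)-5-[(tert-butyldimethylsilyl)oxy]-3-methylpent-3-en-2-one
Product: 4 tert-butyldimethyl{[(2E)-3-methyl-4-(triisopropylsilyloxy)penta-2,4-dien-1-yl]oxy}silane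
Conditions: TIPSOTf, Et3N, CH2Cl2, 0 °C
Reagents that add atoms: triisopropylsilyl trifluoromethanesulfonate, CC(C)[Si](C(C)C)(C(C)C)OS(=O)(=O)C(F)(F)F
Why: Soft enolisation and O-silylation on the methyl side of the ketone (silyl enol ether formation) gives the cross-conjugated 2-silyloxydiene with the (E)-olefin retained.

Step 3
Reactants: 4 tert-butyldimethyl{[(2E)-3-methyl-4-(triisopropylsilyloxy)penta-2,4-dien-1-yl]oxy}silane; 5 2,2,2-trifluoroethyl acrylate
Product: 6 2,2,2-trifluoroethyl (1S,2S)-2-{[(tert-butyldimethylsilyl)oxy]methyl}-3-methyl-4-(triisopropylsilyloxy)cyclohex-3-ene-1-carboxylate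
Conditions: (R)-1-(2-methylphenyl)-3,3-diphenyltetrahydro-1H,3H-pyrrolo[1,2-c][1,3,2]oxazaborole (20 mol%), HN(SO2CF3)2 (18 mol%), CH2Cl2, −78 to −40 °C
Reagents that add atoms: none
Why: Enantioselective Diels–Alder reaction under chiral oxazaborolidinium catalysis, in which the 2-silyloxy group and the substituted diene terminus both direct C10–C11 bonding, the endo mode gives the cis adduct, and the catalyst shields one acrylate face so that the CH2OTBS-bearing carbon (C10) is formed as 2S.

Step 4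
Reactants: 6 2,2,2-trifluoroethyl (1S,2S)-2-{[(tert-butyldimethylsilyl)oxy]methyl}-3-methyl-4-(triisopropylsilyloxy)cyclohex-3-ene-1-carboxylate
Product: 7 2-(trimethylsilyl)ethyl (1S,2S)-2-{[(tert-butyldimethylsilyl)oxy]methyl}-3-methyl-4-(triisopropylsilyloxy)cyclohex-3-ene-1-carboxylate
Conditions: Me3SiCH2CH2OH (10 equiv), Ti(OiPr)4 (0.2 equiv), toluene, 100 °C
Reagents that add atoms: 2-(trimethylsilyl)ethanol, C[Si](C)(C)CCO
Why: Titanate-catalysed transesterification of the activated trifluoroethyl ester installs a fluoride-cleavable ester for the end game without touching either silyl group (epimerisation α to the ester is irrelevant because that centre is enolised next).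

Step 5
Reactants: 7 2-(trimethylsilyl)ethyl (1S,2S)-2-{[(tert-butyldimethylsilyl)oxy]methyl}-3-methyl-4-(triisopropylsilyloxy)cyclohex-3-ene-1-carboxylate
Product: 9 2-(trimethylsilyl)ethyl (1R,2S)-2-{[(tert-butyldimethylsilyl)oxy]methyl}-1-hydroxy-3-methyl-4-(triisopropylsilyloxy)cyclohex-3-ene-1-carboxylate (west fragment), via potassium ester enolate 8 (not isolated)
Conditions: KN(SiMe3)2, THF, −78 °C; then 2-(phenylsulfonyl)-3-phenyloxaziridine; NH4Cl (aq)
Reagents that add atoms: 2-(phenylsulfonyl)-3-phenyloxaziridine, O=S(=O)(N1OC1c1ccccc1)c1ccccc1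
Why: Davis oxidation of the ester enolate, in which the oxaziridine approaches the enolate face anti to the adjacent pseudoaxial CH2OTBS group (allylic strain), giving the tertiary alcohol with the ester cis to CH2OTBS (C11 as in the target).

Step 6
Reactants: 10 4-methoxybenzyl alcohol; 11 allyl bromide
Product: 12 1-methoxy-4-[(prop-2-en-1-yloxy)methyl]benzene (allyl 4-methoxybenzyl ether)
Conditions: NaH, Bu4NI (cat.), THF, 0 °C to rt
Reagents that add atoms: none
Why: Williamson ether synthesis of a primary alkoxide with an allylic bromide.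

Step 7
Reactants: 13 2-bromo-3,3-diethoxyprop-1-ene
Product: 15 2-(diethoxymethyl)prop-2-enal, via 2-lithioacrolein diethyl acetal 14 (not isolated)
Conditions: n-BuLi, THF, −78 °C; then DMF; NH4Cl (aq)
Reagents that add atoms: N,N-dimethylformamide, CN(C)C=O
Why: Bromine–lithium exchange followed by formylation of the vinyllithium with DMF (Bouveault-type) gives the 2-substituted acrolein with C6 masked as an acetal.

Step 8
Reactants: 12 1-methoxy-4-[(prop-2-en-1-yloxy)methyl]benzene; 15 2-(diethoxymethyl)prop-2-enal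
Product: 17 (3S,4S)-2-(diethoxymethyl)-4-[(4-methoxyphenyl)methoxy]hexa-1,5-dien-3-ol, via Z-alkoxyallyl diisopinocampheylborane 16 (not isolated)
Conditions: s-BuLi, THF, −78 °C; (+)-B-methoxydiisopinocampheylborane [(Ipc)2BOMe]; BF3·OEt2; then 15, −78 °C; NaOH, H2O2
Reagents that add atoms: none
Why: Brown asymmetric γ-alkoxyallylboration, in which the (Z)-alkoxyallylborane reacts through a chair transition state to give the syn 3,4-relationship and the isopinocampheyl groups derived from (−)-α-pinene direct Re-face attack on the aldehyde.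

Step 9
Reactants: 17 (3S,4S)-2-(diethoxymethyl)-4-[(4-methoxyphenyl)methoxy]hexa-1,5-dien-3-ol; 18 4-hydroxy-3-methylfuran-2(5H)-one (3-methyltetronic acid)
Product: 19 4-{[(3R,4S)-2-(diethoxymethyl)-4-[(4-methoxyphenyl)methoxy]hexa-1,5-dien-3-yl]oxy}-3-methylfuran-2(5H)-one
Conditions: PPh3, DIAD, toluene, 0 °C to rt
Reagents that add atoms: none
Why: Mitsunobu O-alkylation of the acidic tetronic acid proceeds by SN2 at the activated carbinol, inverting briarane C4 to give the required 3,4-anti ether.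

Step 10
Reactants: 19 4-{[(3R,4S)-2-(diethoxymethyl)-4-[(4-methoxyphenyl)methoxy]hexa-1,5-dien-3-yl]oxy}-3-methylfuran-2(5H)-one
Product: 20 (3R,4S)-4-[(4-methoxyphenyl)methoxy]-2-methylidene-3-[(4-methyl-5-oxo-2,5-dihydrofuran-3-yl)oxy]hex-5-enal
Conditions: pyridinium p-toluenesulfonate (cat.), acetone/H2O, rt
Reagents that add atoms: water, O
Why: Mild acid hydrolysis of the allylic diethyl acetal liberates the enal while the vinylogous ester, the PMB ether and the vinyl group are inert.

Step 11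
Reactants: 20 (3R,4S)-4-[(4-methoxyphenyl)methoxy]-2-methylidene-3-[(4-methyl-5-oxo-2,5-dihydrofuran-3-yl)oxy]hex-5-enal
Product: 22 (5R,7R,7aS)-7-[(tert-butyldimethylsilyl)oxy]-5-{(1S)-1-[(4-methoxyphenyl)methoxy]prop-2-en-1-yl}-3-methyl-6-methylidene-5,6,7,7a-tetrahydro-2H-furo[3,2-b]pyran-2-one, via 2-silyloxyfuran 21 (not isolated)
Conditions: TBSOTf, iPr2NEt, CH2Cl2, −78 °C
Reagents that add atoms: tert-butyldimethylsilyl trifluoromethanesulfonate, CC(C)(C)[Si](C)(C)OS(=O)(=O)C(F)(F)F
Why: Intramolecular vinylogous Mukaiyama aldol reaction, in which the butenolide is converted into a 2-silyloxyfuran whose C5 (briarane C7) attacks the silyl-activated aldehyde through a half-chair six-membered transition state with the C4 side chain and the forming silyloxy group pseudoequatorial, closing the pyran and setting C6 and C7.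

Step 12
Reactants: 22 (5R,7R,7aS)-7-[(tert-butyldimethylsilyl)oxy]-5-{(1S)-1-[(4-methoxyphenyl)methoxy]prop-2-en-1-yl}-3-methyl-6-methylidene-5,6,7,7a-tetrahydro-2H-furo[3,2-b]pyran-2-one
Product: 24 (2R)-2-[(5R,7R,7aS)-7-[(tert-butyldimethylsilyl)oxy]-3-methyl-6-methylidene-2-oxo-5,6,7,7a-tetrahydro-2H-furo[3,2-b]pyran-5-yl]-2-[(4-methoxyphenyl)methoxy]acetaldehyde (east fragment), via vicinal diol 23 (not isolated)
Conditions: OsO4 (2 mol%), NaIO4, 2,6-lutidine, dioxane/H2O, rt
Reagents that add atoms: sodium periodate (oxygen relayed through OsO4), [Na+].[O-][I](=O)(=O)=O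
Why: Lemieux–Johnson oxidative cleavage is selective for the monosubstituted vinyl group because the exocyclic methylene is shielded by the adjacent OTBS group and deactivated by two allylic C–O bonds, and the butenolide alkene is tetrasubstituted and electron-poor.

Step 13
Reactants: 9 west fragment (enol silane); 24 east fragment (aldehyde)
Product: 25 aldol adduct (C14 ketone; 2-OH; 3-OPMB; 6-OTBS; 9-OTBS; 11-OH; C20 2-(trimethylsilyl)ethyl ester; bicyclic butenolide with C8=C17; centres 1, 2, 3, 4, 7, 10, 11 arranged as in the target; 6-OTBS on the face opposite the final chlorine)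
Conditions: Me2AlCl (3 equiv), CH2Cl2, −78 °C
Reagents that add atoms: none
Why: Chelation-controlled Mukaiyama aldol addition, in which Me2AlCl chelates the aldehyde oxygen and the α-OPMB group so the enol silane attacks the anti-Felkin face (2,3-syn, 2R), while the electrophile approaches the tetrasubstituted enol ether anti to the pseudoaxial C10 CH2OTBS group, creating quaternary C1 with C2 trans to C9.

Step 14
Reactants: 25 aldol adduct
Product: 26 diol (25 with C14 reduced to the 14S alcohol, OH cis to C2)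
Conditions: LiBH(sec-Bu)3, THF, −78 °C; NH4Cl (aq)
Reagents that add atoms: none
Why: Diastereoselective ketone reduction by a bulky hydride, which attacks the neopentyl C14 carbonyl from the face of the small C1 methyl group (opposite the large C2 side chain, equatorial trajectory) to give the axial 14S alcohol.

Step 15
Reactants: 26 diol
Product: 27 2,14-diacetate of 26
Conditions: Ac2O, 4-(dimethylamino)pyridine, pyridine, rt
Reagents that add atoms: acetic anhydride, CC(=O)OC(C)=O
Why: Nucleophile-catalysed acetylation esterifies the two secondary alcohols while the tertiary α-hydroxy ester at C11 is too hindered and deactivated to react.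

Step 16
Reactants: 27 2,14-diacetate
Product: 28 diol (27 with both TBS ethers removed; free 6-OH and 9-OH)
Conditions: HF·pyridine, pyridine/THF, 0 °C to rt
Reagents that add atoms: none
Why: Buffered HF desilylation removes the primary and secondary TBS ethers, while the 2-(trimethylsilyl)ethyl ester, the acetates and the PMB ether survive.

Step 17
Reactants: 28 diol
Product: 29 seco-aldehyde (28 with C9 oxidised to CHO)
Conditions: 2,2,6,6-tetramethylpiperidin-1-oxyl (10 mol%), PhI(OAc)2, CH2Cl2, rt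
Reagents that add atoms: none
Why: Oxoammonium (TEMPO) oxidation is selective for the primary C9 alcohol over the hindered secondary allylic C6 alcohol and the tertiary C11 alcohol, under neutral conditions that do not epimerise C10.

Step 18
Reactants: 29 seco-aldehyde
Product: 30 macrocycle (C8–C9 bond closed; 8R; 9S-OH; 17R; saturated γ-lactone; 6-OH; 3-OPMB; 2,14-diacetate; 11-OH; C20 2-(trimethylsilyl)ethyl ester)
Conditions: SmI2 (3 equiv), MeOH, THF (0.003 M), −78 to 0 °C
Reagents that add atoms: none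
Why: Proposed new method: single-electron reduction of the C9 aldehyde by SmI2 gives a nucleophilic ketyl (carbonyl carbon of reversed polarity) that adds 8-exo-trig to the electrophilic β-carbon C8 of the tethered 4-alkoxybutenolide, the C4 tether forcing attack on the C8 face syn to C3 (8R), chelation of trivalent samarium between the ketyl oxygen and the lactone carbonyl expected to favour 9S, and protonation of the samarium enolate placing the C17 methyl trans to C9 (17R, also the thermodynamic epimer); the closest known reaction type is the SmI2-mediated reductive cyclisation of aldehydes onto β-alkoxyacrylates (ketyl–olefin coupling) used for six- and seven-membered cyclic ethers.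

Step 19
Reactants: 30 macrocycle
Product: 31 6S-chloride of 30 (C6 inverted)
Conditions: PPh3, hexachloroacetone, CH2Cl2, −20 to 0 °C
Reagents that add atoms: hexachloroacetone, ClC(Cl)(Cl)C(=O)C(Cl)(Cl)Cl
Why: Magid-type Appel chlorination, in which the allylic C6 alkoxyphosphonium is displaced by chloride in an SN2 process with inversion and without allylic transposition, while the very hindered C9 and tertiary C11 hydroxyls cannot be substituted.

Step 20
Reactants: 31 6S-chloride
Product: 32 3-alcohol (31 after PMB removal; free 3-OH and 9-OH)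
Conditions: DDQ, CH2Cl2/pH 7 buffer, 0 °C
Reagents that add atoms: none
Why: Oxidative cleavage of the PMB ether by DDQ (benzylic hydride abstraction then hemiacetal hydrolysis) frees the C3 hydroxyl without affecting esters, the allylic chloride or the alkene.

Step 21
Reactants: 32 3-alcohol
Product: 33 2-(trimethylsilyl)ethyl ester of the target (2,3,9,14-tetraacetate)
Conditions: Ac2O, 4-(dimethylamino)pyridine, Et3N, CH2Cl2, rt
Reagents that add atoms: acetic anhydride, CC(=O)OC(C)=O
Why: Nucleophile-catalysed acetylation of the two remaining secondary alcohols (C3 and the hindered C9), again sparing the tertiary C11 hydroxyl.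

Step 22
Reactants: 33 2-(trimethylsilyl)ethyl ester of the target
Product: 34 CNP0186125.1 (target acid)
Conditions: tris(dimethylamino)sulfonium difluorotrimethylsilicate [(Me2N)3S][Me3SiF2], DMF, 0 °C; dilute HCl
Reagents that add atoms: none
Why: Fluoride-induced β-elimination of the 2-(trimethylsilyl)ethyl ester releases the carboxylic acid with loss of ethene and fluorotrimethylsilane, under conditions that leave the four acetates, the lactone and the chloride intact.

## Compound list

1 | (tert-butyldimethylsilyloxy)acetaldehyde | O=CCO[Si](C)(C)C(C)(C)C | starting material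
2 | 3-(triphenylphosphoranylidene)butan-2-one | CC(=O)C(C)=P(c1ccccc1)(c1ccccc1)c1ccccc1 | starting material
3 | (E)-5-[(tert-butyldimethylsilyl)oxy]-3-methylpent-3-en-2-one | CC(=O)/C(C)=C/CO[Si](C)(C)C(C)(C)C | intermediate
4 | tert-butyldimethyl{[(2E)-3-methyl-4-(triisopropylsilyloxy)penta-2,4-dien-1-yl]oxy}silane | C=C(O[Si](C(C)C)(C(C)C)C(C)C)/C(C)=C/CO[Si](C)(C)C(C)(C)C | intermediate
5 | 2,2,2-trifluoroethyl acrylate | C=CC(=O)OCC(F)(F)F | starting material
6 | 2,2,2-trifluoroethyl (1S,2S)-2-{[(tert-butyldimethylsilyl)oxy]methyl}-3-methyl-4-(triisopropylsilyloxy)cyclohex-3-ene-1-carboxylate | CC(C)(C)[Si](C)(C)OC[C@@H]1C(C)=C(O[Si](C(C)C)(C(C)C)C(C)C)CC[C@@H]1C(=O)OCC(F)(F)F | intermediate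
7 | 2-(trimethylsilyl)ethyl (1S,2S)-2-{[(tert-butyldimethylsilyl)oxy]methyl}-3-methyl-4-(triisopropylsilyloxy)cyclohex-3-ene-1-carboxylate | CC(C)(C)[Si](C)(C)OC[C@@H]1C(C)=C(O[Si](C(C)C)(C(C)C)C(C)C)CC[C@@H]1C(=O)OCC[Si](C)(C)C | intermediate
8 | potassium ester enolate of 7 (not isolated; one ketene acetal geometry drawn) | [K+].[O-]/C(OCC[Si](C)(C)C)=C1/CCC(O[Si](C(C)C)(C(C)C)C(C)C)=C(C)[C@H]1CO[Si](C)(C)C(C)(C)C | intermediate
9 | 2-(trimethylsilyl)ethyl (1R,2S)-2-{[(tert-butyldimethylsilyl)oxy]methyl}-1-hydroxy-3-methyl-4-(triisopropylsilyloxy)cyclohex-3-ene-1-carboxylate (west fragment) | CC(C)(C)[Si](C)(C)OC[C@@H]1C(C)=C(O[Si](C(C)C)(C(C)C)C(C)C)CC[C@]1(O)C(=O)OCC[Si](C)(C)C | intermediate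
10 | 4-methoxybenzyl alcohol | COc1ccc(CO)cc1 | starting material
11 | allyl bromide | C=CCBr | starting material
12 | 1-methoxy-4-[(prop-2-en-1-yloxy)methyl]benzene | C=CCOCc1ccc(OC)cc1 | intermediate
13 | 2-bromo-3,3-diethoxyprop-1-ene | C=C(Br)C(OCC)OCC | starting material
14 | (3,3-diethoxyprop-1-en-2-yl)lithium (not isolated) | [Li]C(=C)C(OCC)OCC | intermediate
15 | 2-(diethoxymethyl)prop-2-enal | C=C(C=O)C(OCC)OCC | intermediate
16 | [(Z)-3-(4-methoxybenzyloxy)prop-2-en-1-yl]diisopinocampheylborane, Ipc groups from (−)-α-pinene (not isolated) | COc1ccc(CO/C=C\CB([C@H]2C[C@H]3C[C@@H]([C@@H]2C)C3(C)C)[C@H]2C[C@H]3C[C@@H]([C@@H]2C)C3(C)C)cc1 | intermediate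
17 | (3S,4S)-2-(diethoxymethyl)-4-[(4-methoxyphenyl)methoxy]hexa-1,5-dien-3-ol | C=C[C@@H]([C@@H](O)C(=C)C(OCC)OCC)OCc1ccc(OC)cc1 | intermediate
18 | 4-hydroxy-3-methylfuran-2(5H)-one (3-methyltetronic acid) | CC1=C(O)COC1=O | starting material
19 | 4-{[(3R,4S)-2-(diethoxymethyl)-4-[(4-methoxyphenyl)methoxy]hexa-1,5-dien-3-yl]oxy}-3-methylfuran-2(5H)-one | C=C[C@@H]([C@H](OC1=C(C)C(=O)OC1)C(=C)C(OCC)OCC)OCc1ccc(OC)cc1 | intermediate
20 | (3R,4S)-4-[(4-methoxyphenyl)methoxy]-2-methylidene-3-[(4-methyl-5-oxo-2,5-dihydrofuran-3-yl)oxy]hex-5-enal | C=C[C@@H]([C@H](OC1=C(C)C(=O)OC1)C(=C)C=O)OCc1ccc(OC)cc1 | intermediate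
21 | 2-(tert-butyldimethylsilyloxy)furan derived from 20 (not isolated) | C=C[C@@H]([C@H](Oc1coc(O[Si](C)(C)C(C)(C)C)c1C)C(=C)C=O)OCc1ccc(OC)cc1 | intermediate
22 | (5R,7R,7aS)-7-[(tert-butyldimethylsilyl)oxy]-5-{(1S)-1-[(4-methoxyphenyl)methoxy]prop-2-en-1-yl}-3-methyl-6-methylidene-5,6,7,7a-tetrahydro-2H-furo[3,2-b]pyran-2-one | C=C[C@@H]([C@H]1C(=C)[C@@H](O[Si](C)(C)C(C)(C)C)[C@@H]2OC(=O)C(C)=C2O1)OCc1ccc(OC)cc1 | intermediate
23 | vicinal diol from osmylation of the vinyl group of 22 (mixture at the new carbinol; not isolated) | OCC(O)[C@@H]([C@H]1C(=C)[C@@H](O[Si](C)(C)C(C)(C)C)[C@@H]2OC(=O)C(C)=C2O1)OCc1ccc(OC)cc1 | intermediate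
24 | (2R)-2-[(5R,7R,7aS)-7-[(tert-butyldimethylsilyl)oxy]-3-methyl-6-methylidene-2-oxo-5,6,7,7a-tetrahydro-2H-furo[3,2-b]pyran-5-yl]-2-[(4-methoxyphenyl)methoxy]acetaldehyde (east fragment) | O=C[C@@H]([C@H]1C(=C)[C@@H](O[Si](C)(C)C(C)(C)C)[C@@H]2OC(=O)C(C)=C2O1)OCc1ccc(OC)cc1 | intermediate
25 | aldol adduct (C14 ketone; 2-OH; 3-OPMB; 6-OTBS; 9-OTBS; 11-OH; C20 2-(trimethylsilyl)ethyl ester; butenolide C8=C17) | CC(C)(C)[Si](C)(C)OC[C@@H]1[C@](C)(C(=O)CC[C@]1(O)C(=O)OCC[Si](C)(C)C)[C@@H](O)[C@@H]([C@H]1C(=C)[C@@H](O[Si](C)(C)C(C)(C)C)[C@@H]2OC(=O)C(C)=C2O1)OCc1ccc(OC)cc1 | intermediate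
26 | 2,14-diol (25 with 14S-OH) | CC(C)(C)[Si](C)(C)OC[C@@H]1[C@](C)([C@@H](O)CC[C@]1(O)C(=O)OCC[Si](C)(C)C)[C@@H](O)[C@@H]([C@H]1C(=C)[C@@H](O[Si](C)(C)C(C)(C)C)[C@@H]2OC(=O)C(C)=C2O1)OCc1ccc(OC)cc1 | intermediate
27 | 2,14-diacetate of 26 | CC(C)(C)[Si](C)(C)OC[C@@H]1[C@](C)([C@@H](OC(C)=O)CC[C@]1(O)C(=O)OCC[Si](C)(C)C)[C@@H](OC(C)=O)[C@@H]([C@H]1C(=C)[C@@H](O[Si](C)(C)C(C)(C)C)[C@@H]2OC(=O)C(C)=C2O1)OCc1ccc(OC)cc1 | intermediate
28 | 6,9-diol (27 without TBS groups) | OC[C@@H]1[C@](C)([C@@H](OC(C)=O)CC[C@]1(O)C(=O)OCC[Si](C)(C)C)[C@@H](OC(C)=O)[C@@H]([C@H]1C(=C)[C@@H](O)[C@@H]2OC(=O)C(C)=C2O1)OCc1ccc(OC)cc1 | intermediate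
29 | seco-aldehyde (C9 CHO) | O=C[C@@H]1[C@](C)([C@@H](OC(C)=O)CC[C@]1(O)C(=O)OCC[Si](C)(C)C)[C@@H](OC(C)=O)[C@@H]([C@H]1C(=C)[C@@H](O)[C@@H]2OC(=O)C(C)=C2O1)OCc1ccc(OC)cc1 | intermediate
30 | macrocycle (8R; 9S-OH; 17R; 6-OH; 3-OPMB; 2,14-diacetate; 11-OH; 2-(trimethylsilyl)ethyl ester) | C=C1[C@H]2O[C@]3([C@@H](C)C(=O)O[C@H]3[C@@H]1O)[C@@H](O)[C@@H]1[C@](C)([C@@H](OC(C)=O)CC[C@]1(O)C(=O)OCC[Si](C)(C)C)[C@@H](OC(C)=O)[C@@H]2OCc1ccc(OC)cc1 | intermediate
31 | 6S-chloride of 30 | C=C1[C@H]2O[C@]3([C@@H](C)C(=O)O[C@H]3[C@H]1Cl)[C@@H](O)[C@@H]1[C@](C)([C@@H](OC(C)=O)CC[C@]1(O)C(=O)OCC[Si](C)(C)C)[C@@H](OC(C)=O)[C@@H]2OCc1ccc(OC)cc1 | intermediate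
32 | 3,9-diol (31 without PMB) | C=C1[C@H]2O[C@]3([C@@H](C)C(=O)O[C@H]3[C@H]1Cl)[C@@H](O)[C@@H]1[C@](C)([C@@H](OC(C)=O)CC[C@]1(O)C(=O)OCC[Si](C)(C)C)[C@@H](OC(C)=O)[C@@H]2O | intermediate
33 | 2-(trimethylsilyl)ethyl ester of the target (2,3,9,14-tetraacetate) | C=C1[C@H]2O[C@]3([C@@H](C)C(=O)O[C@H]3[C@H]1Cl)[C@@H](OC(C)=O)[C@@H]1[C@](C)([C@@H](OC(C)=O)CC[C@]1(O)C(=O)OCC[Si](C)(C)C)[C@@H](OC(C)=O)[C@@H]2OC(C)=O | intermediate
34 | CNP0186125.1, (1R,2R,3R,4R,6S,7R,8R,9S,10S,11R,14S,17R)-2,3,9,14-tetraacetoxy-6-chloro-4,8-epoxy-11-hydroxybriar-5(16)-en-18,7-olid-20-oic acid | C=C1[C@H]2O[C@]3([C@@H](C)C(=O)O[C@H]3[C@H]1Cl)[C@@H](OC(C)=O)[C@@H]1[C@](C)([C@@H](OC(C)=O)CC[C@]1(O)C(=O)O)[C@@H](OC(C)=O)[C@@H]2OC(C)=O | target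

## Step count and risks

Total steps: 22. Longest linear sequence: 16 steps (step 6, then steps 8 to 22).

Most likely to fail, step 18 (ketyl macrocyclisation onto a fully substituted β-carbon; C9 configuration uncertain). The fallback sets out from seco-aldehyde 29 and comes back at macrocycle 30. Pinnick oxidation (NaClO2, NaH2PO4, 2-methylbut-2-ene) gives the carboxylic acid F1. PhSeSePh and PBu3 convert it into the phenyl selenoester F2. Under (Me3Si)3SiH with Et3B/O2 at high dilution, the derived acyl radical, again a nucleophilic acyl carbon, cyclises onto C8 of the butenolide to give the C9 ketone F3. Reduction with NaBH4/CeCl3 from the less hindered face then gives 30, so the C9 configuration is set in a separate step.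

Second, step 13 (hindered quaternary-centre-forming aldol between two complex partners). The fallback sets out from west fragment 9 and comes back at aldol adduct 25. N-Bromosuccinimide converts the enol silane into the α-bromo ketone F4 (bromine anti to the CH2OTBS group). SmI2 in THF at −78 °C in the presence of aldehyde 24 then generates the samarium enolate regiospecifically under neutral conditions, and a Reformatsky-type aldol onto the chelated α-alkoxy aldehyde gives 25.

Third, step 12 (chemoselective cleavage of the vinyl group beside the exocyclic methylene). The fallback sets out from enal 20 and comes back at east fragment 24, replacing steps 11 and 12. At this stage the other alkene is an electron-poor conjugated enal, so OsO4 (cat.) with N-methylmorpholine N-oxide dihydroxylates only the vinyl group to give the diol F5. 2,2-Dimethoxypropane with pyridinium p-toluenesulfonate gives the acetonide F6. The TBSOTf/iPr2NEt vinylogous aldol then gives the bicyclic acetonide F7, and H5IO6 in ethyl acetate unmasks and cleaves the terminal acetonide in one operation to give 24.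

## Further compounds

F1 | step 18 | C9 carboxylic acid from 29 | OC(=O)[C@@H]1[C@](C)([C@@H](OC(C)=O)CC[C@]1(O)C(=O)OCC[Si](C)(C)C)[C@@H](OC(C)=O)[C@@H]([C@H]1C(=C)[C@@H](O)[C@@H]2OC(=O)C(C)=C2O1)OCc1ccc(OC)cc1
F2 | step 18 | Se-phenyl selenoester of F1 | O=C([Se]c1ccccc1)[C@@H]1[C@](C)([C@@H](OC(C)=O)CC[C@]1(O)C(=O)OCC[Si](C)(C)C)[C@@H](OC(C)=O)[C@@H]([C@H]1C(=C)[C@@H](O)[C@@H]2OC(=O)C(C)=C2O1)OCc1ccc(OC)cc1
F3 | step 18 | macrocyclic C9 ketone (30 with C9=O) | C=C1[C@H]2O[C@]3([C@@H](C)C(=O)O[C@H]3[C@@H]1O)C(=O)[C@@H]1[C@](C)([C@@H](OC(C)=O)CC[C@]1(O)C(=O)OCC[Si](C)(C)C)[C@@H](OC(C)=O)[C@@H]2OCc1ccc(OC)cc1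
F4 | step 13 | α-bromo ketone from 9 (C14 ketone, C1 bromide) | CC(C)(C)[Si](C)(C)OC[C@@H]1[C@@](C)(Br)C(=O)CC[C@]1(O)C(=O)OCC[Si](C)(C)C
F5 | step 12 | vicinal diol from the vinyl group of 20 (mixture at the new carbinol) | OCC(O)[C@@H]([C@H](OC1=C(C)C(=O)OC1)C(=C)C=O)OCc1ccc(OC)cc1
F6 | step 12 | acetonide of F5 | CC1(C)OCC(O1)[C@@H]([C@H](OC1=C(C)C(=O)OC1)C(=C)C=O)OCc1ccc(OC)cc1
F7 | step 12 | bicyclic TBS ether carrying the acetonide (analogue of 22) | CC1(C)OCC(O1)[C@@H]([C@H]1C(=C)[C@@H](O[Si](C)(C)C(C)(C)C)[C@@H]2OC(=O)C(C)=C2O1)OCc1ccc(OC)cc1
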